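## The problem

The target is a 12-membered head-to-tail diolide. Ring A (the arene with one aryl H) and ring B (the fully substituted arene) each carry a carboxyl group and, ortho to it, a 1,2-dihydroxypropyl chain; the carboxyl of each ring esterifies the C-methyl carbinol of the other ring's chain. The four stereocentres form two threo pairs of opposite sense, (S,S) on the ring A chain and (R,R) on the ring B chain. The pairs are too far apart to control one another, so each half needs its own absolute control. Inside one chain the benzylic and the C-methyl carbon are neighbours and can be set one after the other under a single chiral director. Both aroyl carbons lie between an oxygen substituent and a branched benzylic carbon, so ester formation by attack at these carbonyl groups is slow. Every chain oxygen is a latent internal nucleophile: a free C-methyl carbinol can close a six-membered isochromanone on the carboxyl of its own ring, and a free benzylic carbinol a five-membered phthalide. The macrocycle and its open precursors will therefore not survive alkoxide, strong acid or long heating once these hydroxyls are free, and the benzylic C–O bonds can be lost on forcing hydrogenolysis. The feature that opens the key step is the ring A side chain: the aryl-bound oxygenated carbon and the oxygenated C-methyl carbon can each be inserted as a CHCl unit into a carbon–boron bond, and the ring carbon bearing the chain is the one position of 2-methoxyresorcinol with no ortho substituent, so boron can be placed there first.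

## Retrosynthesis

Target 39 is traced to hepta-O-benzyl diolide 38 by cutting seven O–benzyl bonds. Benzyl is used on the five phenols and on both benzylic oxygens, so one neutral hydrogenolysis ends the synthesis and the benzylic hydroxyls never face an ester while an acid or base is present. The forward step must cleave O–CH2Ph bonds and leave the hindered aryl–CH–O bonds.

Diolide 38 is opened at the acyl C–O bond of the ring A ester to give seco acid 37. This ester is chosen over the ring B ester because the ring A acid is a 2-alkyl-4,6-dialkoxybenzoic acid, the class for which carboxyl-activated macrolactonisation is established, whereas the ring B carboxyl sits on a hexasubstituted ring. Cutting the O–alkyl bond instead would need the epimeric carbinol. The forward step must close a 12-membered ring faster than the free carbinol attacks the neighbouring ring B ester.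

Seco acid 37 comes from diester 35 by removal of an allyl ester (to acid 36) and a silyl ether. In 35 the aryl–carbonyl C–C bond of the ring B ester is cut, giving aryl bromide 33 (as aryllithium 34) and imidazole carboxylate 20. This reverses the usual polarity: the most hindered ester is made by carbon–carbon bond formation and not by acylation with a hexasubstituted benzoic acid. The precursors are two monocyclic halves of similar size; the forward step needs an aryllithium that tolerates benzyl and silyl ethers at low temperature.

Imidazole carboxylate 20 derives from hydroxy allyl ester 19, and this from lactone 17, which stores the ring A carboxyl and the chain carbinol in one stable ring. Lactone 17 comes from bromo alcohol 14 by bromine–lithium exchange and carboxylation, and 14 from alcohol 13 by bromination at one of two equivalent ring positions. No protecting group is spent on the ring A carbinol.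

Aryl bromide 33 is traced through phenol 32 to dibromide 29, silyl ether 28 and alcohol 27. The two equivalent positions next to the chain are both brominated; one bromine becomes the extra oxygen of ring B and the other the site of metalation. This keeps ring B on the same intermediates as ring A instead of requiring a separate tetra-oxygenated arene.

Alcohol 13 arises from boronate 12 by oxidation of the C–B bond with retention. Boronate 12 is cut at two bonds, the chain C–C bond and the C–CH3 bond, giving α-benzyloxybenzyl boronate 10, dichloromethane 8 and a methyl Grignard reagent. One chiral diol controls both insertions, so the threo relationship follows without a second source of chirality. Alcohol 27 comes in the same way from boronate 26 and boronate 24 in the mirror-image series.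

Boronate 10 is traced through α-chloro boronate 9 to aryl boronate 7 and a second molecule of 8; the benzylic oxygen enters as benzyloxide. Boronates 24 and 23 relate in the same way to aryl boronate 22.

Aryl boronates 7 and 22 are the esters of one boronic acid 5 with (+)-pinanediol 6 and (−)-pinanediol 21. Acid 5 is prepared once from pinacol boronate 4, isolated and divided between the two enantiomeric series, so it is the last common intermediate of the two halves. The C–B bond of 4 is cut back to bis-silyl ether 2 and 2-methoxyresorcinol 1 through silyl boronate 3. The borylation is run on silyl ethers because benzyl ethers would offer unhindered phenyl C–H bonds to the catalyst; benzyl groups are put on directly afterwards.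

## Roads not taken

Alternative 1: Ring B is built instead of decorated. The cut runs through the arene bond between the chain-bearing carbon and the neighbouring hydroxylated carbon of ring B. In the forward sense cyclobutenone A1, which carries the tert-butoxy and methoxy groups, a PMB-protected hydroxymethyl arm and the (R,R)-diol as its acetonide, is heated. The four-membered ring opens to a dienylketene, the ketene carbon bonds to the chain-bearing alkene carbon in a six-electron electrocyclisation, and tautomerisation gives hydroquinone A2.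
- Merits: all six substituents of ring B are placed by construction, so no regiochemical question arises on a crowded arene.
- Weak points: the two alkoxy groups must be told apart when the four-membered precursor is assembled. The carboxyl carbon arrives at the alcohol oxidation level and needs two oxidations between two ortho substituents. The chain stereocentres must be made separately and survive thermolysis as an allylic acetal. The sequence serves ring B only.
- Comparison: for the oxygen pattern of ring B this road is cleaner than the chosen one, which must break the symmetry of dibromide 29 by a single bromine–lithium exchange (step 21). The chosen plan sets against it a common boronic acid 5 for both rings, one stereochemical method used twice with antipodal diols, and a ring B branch no longer than the ring A branch.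

Alternative 2: The macrocycle is closed at the O–alkyl bond of the ring A ester instead of its acyl bond. Seco acid A3 carries the ring B C-methyl carbinol in the (S) configuration; PPh3/DIAD activates it and the ring A carboxylate displaces it with inversion to (R), giving protected diolide A4.
- Merits: no di-ortho-substituted carboxyl is activated, so there is no hindered acyl substitution and no neighbouring-group attack on an acylating species. Alkylative esterification is the best-established route to esters of such benzoic acids.
- Weak points: the ring B chain must be erythro before closure, which two insertions under one director do not deliver, so the director must be changed between insertions or the carbinol inverted in extra steps. The activated carbinol is secondary, branched and next to a benzylic silyloxy carbon, so elimination and slow displacement threaten. The benzylic silyl ethers add a fluoride step when the molecule is most fragile.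
- Comparison: at the ring closure itself this road is the stronger one, and an alkylative closure is kept as the fallback for step 26. The chosen plan sets against it that both chains are used exactly as the boronate chemistry delivers them, and that the more hindered ring B ester is made without any acylation (step 23), leaving one acylative ester formation at the less hindered ring A carboxyl.

Alternative 3: Ring A is made last, on the closed macrocycle. The cut removes the two arene bonds of ring A that flank its carbonyl-bearing and chain-bearing carbons. Macrocyclic ynoate A5, in which an alkyne stands for these two carbons, reacts with diene A6 in a [4+2] cycloaddition; loss of methanol aromatises the adduct to A7 with the ring A phenols free.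
- Merits: the macrolactonisation is done on an unhindered alkynoic acid, ring A appears with its oxygen pattern and its single aryl hydrogen fixed by the diene, and the step is strongly convergent.
- Weak points: a 12-membered ring holding an alkyne, an ortho-phenylene unit and two esters is strained, and its closure is uncertain. The regiochemistry relies on the ketene acetal terminus of A6 adding to the carbon next to the carbonyl, which the macrocycle may perturb. A6 is a heavily oxygenated, moisture-sensitive diene. The propargylic stereocentre of the ring A chain would need another method, so the boronate chemistry would serve ring B only. Two free phenols beside benzyl and silyl ethers lengthen the end game.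
- Comparison: this road avoids every hindered acyl substitution at ring A and is shorter in the ring A series. The chosen plan offers stereocontrol of both chains by one reagent class, intermediates without ring strain and a single global deprotection.

Key step: step 8

Remark on descriptors: boron ranks below carbon, so the benzylic carbon is (R) in 10 and 12 and (S) in 13 although its spatial arrangement is unchanged; the same holds with opposite signs in the ring B series.

Remark on intermediates: lithium borate complexes and activated acyl species are transient and are described in the Why lines; organolithium forms of numbered substrates and telescoped compounds carry numbers.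

Assumption: the target is taken to be isolable as drawn, so its phenolic and benzylic hydroxyls are set free only in the last step under neutral conditions.

## Steps

Step 1
Reactants: 1 2-methoxyresorcinol
Product: 2 1,3-bis(tert-butyldimethylsilyloxy)-2-methoxybenzene
Conditions: TBSCl, imidazole, DMF, rt
Reagents that add atoms: tert-butyldimethylsilyl chloride, CC(C)(C)[Si](C)(C)Cl
Why: Imidazole-promoted silylation of phenols; silyl ethers are used here because, unlike benzyl ethers, they carry no aryl C–H bonds that could be borylated in step 2.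

Step 2
Reactants: 2 1,3-bis(tert-butyldimethylsilyloxy)-2-methoxybenzene
Product: 3 2-[3,5-bis(tert-butyldimethylsilyloxy)-4-methoxyphenyl]-4,4,5,5-tetramethyl-1,3,2-dioxaborolane
Conditions: B2pin2, [Ir(OMe)(cod)]2 (cat.), 4,4'-di-tert-butyl-2,2'-bipyridine (cat.), cyclohexane, 80 °C
Reagents that add atoms: bis(pinacolato)diboron, CC1(C)OB(OC1(C)C)B1OC(C)(C)C(C)(C)O1
Why: Iridium-catalysed C–H borylation is governed by sterics; in 2 only the C–H para to the methoxy group has no ortho substituent, so boron should enter there alone.

Step 3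
Reactants: 3 2-[3,5-bis(tert-butyldimethylsilyloxy)-4-methoxyphenyl]-4,4,5,5-tetramethyl-1,3,2-dioxaborolane
Product: 4 2-[3,5-bis(benzyloxy)-4-methoxyphenyl]-4,4,5,5-tetramethyl-1,3,2-dioxaborolane
Conditions: KF, BnBr, DMF, rt
Reagents that add atoms: benzyl bromide, BrCc1ccccc1
Why: Fluoride cleaves the aryl silyl ethers and the phenoxides are benzylated in the same pot (desilylative Williamson etherification); the pinacol boronate tolerates KF in dry DMF.

Step 4
Reactants: 4 2-[3,5-bis(benzyloxy)-4-methoxyphenyl]-4,4,5,5-tetramethyl-1,3,2-dioxaborolane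
Product: 5 [3,5-bis(benzyloxy)-4-methoxyphenyl]boronic acid
Conditions: NaIO4, NH4OAc, acetone/H2O, rt; extraction and isolation
Reagents that add atoms: water, O
Why: Oxidative hydrolysis of a pinacol boronate: periodate cleaves the pinacol released on hydrolysis to acetone and so drives 4 to the boronic acid, which is isolated once and divided between the two enantiomeric series; no stereocentre is formed.

Step 5
Reactants: 5 [3,5-bis(benzyloxy)-4-methoxyphenyl]boronic acid; 6 (+)-pinanediol, (1S,2S,3R,5S)-2,6,6-trimethylbicyclo[3.1.1]heptane-2,3-diol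
Product: 7 (+)-pinanediol [3,5-bis(benzyloxy)-4-methoxyphenyl]boronate
Conditions: 6, Et2O, rt
Reagents that add atoms: none
Why: Boronic ester formation: the boronic acid condenses with the rigid cis-diol at room temperature to the robust five-membered cyclic ester with loss of water; no stereocentre is formed.

Step 6
Reactants: 7 (+)-pinanediol [3,5-bis(benzyloxy)-4-methoxyphenyl]boronate; 8 dichloromethane
Product: 9 (+)-pinanediol {(S)-[3,5-bis(benzyloxy)-4-methoxyphenyl](chloro)methyl}boronate
Conditions: 8, n-BuLi, THF, −100 °C; then 7; ZnCl2, −100 °C to rt; aqueous work-up, crude product used at once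
Reagents that add atoms: none
Why: Matteson homologation: LiCHCl2 adds to boron and the aryl group migrates from the transient ate complex with loss of the chloride selected by the pinanediol, which for the (+)-diol gives the (S)-chloride; ZnCl2 binds free chloride and limits epimerisation of this benzylic halide.

Step 7
Reactants: 9 (+)-pinanediol {(S)-[3,5-bis(benzyloxy)-4-methoxyphenyl](chloro)methyl}boronate
Product: 10 (+)-pinanediol {(R)-(benzyloxy)[3,5-bis(benzyloxy)-4-methoxyphenyl]methyl}boronate
Conditions: BnOH, n-BuLi, THF, 0 °C; then 9, −78 °C to rt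
Reagents that add atoms: benzyl alcohol (used as lithium benzyloxide), OCc1ccccc1
Why: Lithium benzyloxide adds to boron and the benzyloxy group migrates to carbon with inversion, turning the (S)-chloride into the (R)-benzyl ether (alkoxide displacement on an α-chloro boronic ester); 9 is used fresh and cold because chloride can epimerise the benzylic centre.

Step 8
Reactants: 10 (+)-pinanediol {(R)-(benzyloxy)[3,5-bis(benzyloxy)-4-methoxyphenyl]methyl}boronate; 8 dichloromethane
Product: 12 (+)-pinanediol {(1R,2S)-1-(benzyloxy)-1-[3,5-bis(benzyloxy)-4-methoxyphenyl]propan-2-yl}boronate, via chloro boronate 11 (not isolated)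
Conditions: 8, n-BuLi, THF, −100 °C; then 10; ZnCl2, −100 °C to rt; recooled to −78 °C, MeMgBr (Et2O), then to rt
Reagents that add atoms: methylmagnesium bromide, C[Mg]Br
Why: LiCHCl2 adds to the boron of 10 to give a transient dichloromethyl ate complex, and on warming with ZnCl2 the benzylic carbon migrates from boron to carbon with retention and expels one of the two diastereotopic chlorides, which forms the chain C–C bond and gives chloro boronate 11. The (+)-pinanediol framework decides which chloride is anti to the migrating group, so the new CHCl carbon should be (S); the benzylic centre, made under the same director in steps 6 and 7, is a spectator. MeMgBr then adds to boron and its methyl group migrates with inversion at carbon as chloride leaves, which forms the C–CH3 bond and sets the C-methyl stereocentre as (S) at the C–B carbon, threo to the benzyloxy carbon. The closest known reaction type is the Matteson homologation of α-benzyloxyalkyl pinanediol boronates followed by Grignard displacement. No ring is closed. Three selectivities are needed: chloride diastereoselection, secured by the rigid diol and by ZnCl2, which accelerates the directed migration; configurational stability of 11, secured by ZnCl2 binding free chloride; and migration in preference to β-elimination of benzyloxide from the ate complexes, secured by keeping them cold and adding the Grignard reagent at −78 °C. The benzylic nature of the migrating carbon raises its migratory aptitude and offsets the retarding α-oxygen.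

Step 9
Reactants: 12 (+)-pinanediol {(1R,2S)-1-(benzyloxy)-1-[3,5-bis(benzyloxy)-4-methoxyphenyl]propan-2-yl}boronate
Product: 13 (1S,2S)-1-(benzyloxy)-1-[3,5-bis(benzyloxy)-4-methoxyphenyl]propan-2-ol
Conditions: 30% H2O2, aq NaOH, THF, 0 °C to rt
Reagents that add atoms: hydrogen peroxide, OO
Why: Basic peroxide oxidises the C–B bond by a 1,2-shift of carbon from boron to oxygen with retention, so the (S)-C–B carbon becomes the (S)-carbinol; benzyl ethers are inert.

Step 10
Reactants: 13 (1S,2S)-1-(benzyloxy)-1-[3,5-bis(benzyloxy)-4-methoxyphenyl]propan-2-ol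
Product: 14 (1S,2S)-1-(benzyloxy)-1-[3,5-bis(benzyloxy)-2-bromo-4-methoxyphenyl]propan-2-ol
Conditions: NBS (1 equiv), MeCN, 0 °C, dark
Reagents that add atoms: N-bromosuccinimide, O=C1CCC(=O)N1Br
Why: Electrophilic aromatic bromination; the two free ring positions are equivalent and each is ortho and para to a benzyloxy group, and the first bromine slows entry of a second.

Step 11
Reactants: 14 (1S,2S)-1-(benzyloxy)-1-[3,5-bis(benzyloxy)-2-bromo-4-methoxyphenyl]propan-2-ol
Product: 17 (3S,4S)-4,6,8-tris(benzyloxy)-7-methoxy-3-methylisochroman-1-one, via dilithio aryl alkoxide 15 (not isolated), via hydroxy acid 16 (not isolated)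
Conditions: n-BuLi (2.1 equiv), THF, −78 °C; CO2; aq HCl; then TsOH·H2O (cat.), CH2Cl2, rt
Reagents that add atoms: carbon dioxide, O=C=O
Why: The first equivalent of n-BuLi deprotonates the carbinol and the second effects bromine–lithium exchange; carboxylation and acidification give hydroxy acid 16, which closes by acid-catalysed lactonisation to the six-membered lactone, a stable store for both functions, with the stereocentres untouched.

Step 12
Reactants: 17 (3S,4S)-4,6,8-tris(benzyloxy)-7-methoxy-3-methylisochroman-1-one
Product: 19 allyl 2-[(1S,2S)-1-(benzyloxy)-2-hydroxypropyl]-4,6-bis(benzyloxy)-5-methoxybenzoate, via potassium carboxylate 18 (not isolated)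
Conditions: KOH, THF/MeOH/H2O, 40 °C; evaporation to dryness; allyl bromide, DMF, rt
Reagents that add atoms: potassium hydroxide, [K+].[OH-]; allyl bromide, C=CCBr
Why: Saponification opens the lactone by acyl–oxygen cleavage and the carboxylate is O-alkylated by allyl bromide, so the ester forms without attack at the hindered carbonyl; the neutral carbinol is not alkylated.

Step 13
Reactants: 19 allyl 2-[(1S,2S)-1-(benzyloxy)-2-hydroxypropyl]-4,6-bis(benzyloxy)-5-methoxybenzoate
Product: 20 (1S,2S)-1-(benzyloxy)-1-{2-[(allyloxy)carbonyl]-3,5-bis(benzyloxy)-4-methoxyphenyl}propan-2-yl 1H-imidazole-1-carboxylate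
Conditions: 1,1'-carbonyldiimidazole, CH2Cl2, rt
Reagents that add atoms: 1,1'-carbonyldiimidazole, O=C(n1ccnc1)n1ccnc1
Why: Secondary alcohols react with carbonyldiimidazole to give stable alkyl imidazole-1-carboxylates; this places on the ring A chain oxygen the carbonyl carbon that will become the ring B ester carbon.

Step 14
Reactants: 5 [3,5-bis(benzyloxy)-4-methoxyphenyl]boronic acid; 21 (−)-pinanediol, (1R,2R,3S,5R)-2,6,6-trimethylbicyclo[3.1.1]heptane-2,3-diol
Product: 22 (−)-pinanediol [3,5-bis(benzyloxy)-4-methoxyphenyl]boronate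
Conditions: 21, Et2O, rt
Reagents that add atoms: none
Why: Boronic ester formation as in step 5, run on the second portion of acid 5 with the antipodal diol that will direct the (R,R) series.

Step 15
Reactants: 22 (−)-pinanediol [3,5-bis(benzyloxy)-4-methoxyphenyl]boronate; 8 dichloromethane
Product: 23 (−)-pinanediol {(R)-[3,5-bis(benzyloxy)-4-methoxyphenyl](chloro)methyl}boronate
Conditions: 8, n-BuLi, THF, −100 °C; then 22; ZnCl2, −100 °C to rt; aqueous work-up, crude product used at once
Reagents that add atoms: none
Why: Matteson homologation as in step 6; the (−)-diol selects the other chloride and gives the (R)-chloride.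

Step 16
Reactants: 23 (−)-pinanediol {(R)-[3,5-bis(benzyloxy)-4-methoxyphenyl](chloro)methyl}boronate
Product: 24 (−)-pinanediol {(S)-(benzyloxy)[3,5-bis(benzyloxy)-4-methoxyphenyl]methyl}boronate
Conditions: BnOH, n-BuLi, THF, 0 °C; then 23, −78 °C to rt
Reagents that add atoms: benzyl alcohol (used as lithium benzyloxide), OCc1ccccc1
Why: Alkoxide displacement with inversion through the borate, as in step 7, gives the (S)-benzyl ether.

Step 17
Reactants: 24 (−)-pinanediol {(S)-(benzyloxy)[3,5-bis(benzyloxy)-4-methoxyphenyl]methyl}boronate; 8 dichloromethane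
Product: 26 (−)-pinanediol {(1S,2R)-1-(benzyloxy)-1-[3,5-bis(benzyloxy)-4-methoxyphenyl]propan-2-yl}boronate, via chloro boronate 25 (not isolated)
Conditions: 8, n-BuLi, THF, −100 °C; then 24; ZnCl2, −100 °C to rt; recooled to −78 °C, MeMgBr (Et2O), then to rt
Reagents that add atoms: methylmagnesium bromide, C[Mg]Br
Why: Mirror image of step 8: directed insertion gives the (R)-CHCl carbon of 25, and methyl migration with inversion sets the (R)-C–B carbon, threo to the benzyloxy carbon.

Step 18
Reactants: 26 (−)-pinanediol {(1S,2R)-1-(benzyloxy)-1-[3,5-bis(benzyloxy)-4-methoxyphenyl]propan-2-yl}boronate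
Product: 27 (1R,2R)-1-(benzyloxy)-1-[3,5-bis(benzyloxy)-4-methoxyphenyl]propan-2-ol
Conditions: 30% H2O2, aq NaOH, THF, 0 °C to rt
Reagents that add atoms: hydrogen peroxide, OO
Why: Oxidation of the C–B bond with retention, as in step 9.

Step 19
Reactants: 27 (1R,2R)-1-(benzyloxy)-1-[3,5-bis(benzyloxy)-4-methoxyphenyl]propan-2-ol
Product: 28 tert-butyl{[(1R,2R)-1-(benzyloxy)-1-[3,5-bis(benzyloxy)-4-methoxyphenyl]propan-2-yl]oxy}dimethylsilane
Conditions: TBSOTf, 2,6-lutidine, CH2Cl2, 0 °C
Reagents that add atoms: tert-butyldimethylsilyl trifluoromethanesulfonate, CC(C)(C)[Si](C)(C)OS(=O)(=O)C(F)(F)F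
Why: Silyl triflate/lutidine silylation of a hindered secondary alcohol; the silyl ether masks the carbinol through the organolithium steps.

Step 20
Reactants: 28 tert-butyl{[(1R,2R)-1-(benzyloxy)-1-[3,5-bis(benzyloxy)-4-methoxyphenyl]propan-2-yl]oxy}dimethylsilane
Product: 29 tert-butyl{[(1R,2R)-1-(benzyloxy)-1-[3,5-bis(benzyloxy)-2,6-dibromo-4-methoxyphenyl]propan-2-yl]oxy}dimethylsilane
Conditions: NBS (2.1 equiv), MeCN, 0 °C to rt, dark
Reagents that add atoms: N-bromosuccinimide, O=C1CCC(=O)N1Br
Why: Twofold electrophilic bromination at the two equivalent positions flanking the chain, each ortho and para to a benzyloxy group.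

Step 21
Reactants: 29 tert-butyl{[(1R,2R)-1-(benzyloxy)-1-[3,5-bis(benzyloxy)-2,6-dibromo-4-methoxyphenyl]propan-2-yl]oxy}dimethylsilane
Product: 32 2-[(1R,2R)-1-(benzyloxy)-2-(tert-butyldimethylsilyloxy)propyl]-4,6-bis(benzyloxy)-3-bromo-5-methoxyphenol, via aryllithium 30 (not isolated), via dimethyl arylboronate 31 (not isolated)
Conditions: n-BuLi (1.0 equiv), THF, −78 °C; B(OMe)3, −78 to 0 °C; 30% H2O2, aq NaOH, 0 °C
Reagents that add atoms: hydrogen peroxide, OO
Why: One equivalent of n-BuLi exchanges one of the two equivalent bromines, a second exchange to a dianion being slow; borylation and basic peroxide oxidation convert the aryllithium into the phenol, which is the extra oxygen of ring B.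

Step 22
Reactants: 32 2-[(1R,2R)-1-(benzyloxy)-2-(tert-butyldimethylsilyloxy)propyl]-4,6-bis(benzyloxy)-3-bromo-5-methoxyphenol
Product: 33 tert-butyl{[(1R,2R)-1-(benzyloxy)-1-[2,3,5-tris(benzyloxy)-6-bromo-4-methoxyphenyl]propan-2-yl]oxy}dimethylsilane
Conditions: BnBr, K2CO3, DMF, 50 °C
Reagents that add atoms: benzyl bromide, BrCc1ccccc1
Why: Williamson etherification of the hindered phenol; the secondary silyl ether is stable to carbonate.

Step 23
Reactants: 33 tert-butyl{[(1R,2R)-1-(benzyloxy)-1-[2,3,5-tris(benzyloxy)-6-bromo-4-methoxyphenyl]propan-2-yl]oxy}dimethylsilane; 20 (1S,2S)-1-(benzyloxy)-1-{2-[(allyloxy)carbonyl]-3,5-bis(benzyloxy)-4-methoxyphenyl}propan-2-yl 1H-imidazole-1-carboxylate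
Product: 35 allyl 2-[(1S,2S)-1-(benzyloxy)-2-({2-[(1R,2R)-1-(benzyloxy)-2-(tert-butyldimethylsilyloxy)propyl]-3,4,6-tris(benzyloxy)-5-methoxybenzoyl}oxy)propyl]-4,6-bis(benzyloxy)-5-methoxybenzoate, via aryllithium 34 (not isolated)
Conditions: 33, n-BuLi, THF, −78 °C; then 20 in THF, −78 to −20 °C; aq NH4Cl
Reagents that add atoms: none
Why: Bromine–lithium exchange followed by acylation of the aryllithium with an alkyl imidazole-1-carboxylate, the ester synthesis known for organometallic reagents with alkoxycarbonyl azolides and chloroformates; the ring B ester is thus made by C–C bond formation. The new ester is shielded by two ortho substituents against a second addition, and the hindered allyl ester of 20 is spared.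

Step 24
Reactants: 35 allyl 2-[(1S,2S)-1-(benzyloxy)-2-({2-[(1R,2R)-1-(benzyloxy)-2-(tert-butyldimethylsilyloxy)propyl]-3,4,6-tris(benzyloxy)-5-methoxybenzoyl}oxy)propyl]-4,6-bis(benzyloxy)-5-methoxybenzoate
Product: 36 2-[(1S,2S)-1-(benzyloxy)-2-({2-[(1R,2R)-1-(benzyloxy)-2-(tert-butyldimethylsilyloxy)propyl]-3,4,6-tris(benzyloxy)-5-methoxybenzoyl}oxy)propyl]-4,6-bis(benzyloxy)-5-methoxybenzoic acid
Conditions: Pd(PPh3)4 (cat.), morpholine, THF, rt
Reagents that add atoms: none
Why: Palladium-catalysed allyl transfer to morpholine cleaves the ester at the O–allyl bond through a π-allyl complex, so hindrance at the acyl carbon is irrelevant and the other ester is untouched.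

Step 25
Reactants: 36 2-[(1S,2S)-1-(benzyloxy)-2-({2-[(1R,2R)-1-(benzyloxy)-2-(tert-butyldimethylsilyloxy)propyl]-3,4,6-tris(benzyloxy)-5-methoxybenzoyl}oxy)propyl]-4,6-bis(benzyloxy)-5-methoxybenzoic acid
Product: 37 2-[(1S,2S)-1-(benzyloxy)-2-({2-[(1R,2R)-1-(benzyloxy)-2-hydroxypropyl]-3,4,6-tris(benzyloxy)-5-methoxybenzoyl}oxy)propyl]-4,6-bis(benzyloxy)-5-methoxybenzoic acid
Conditions: HF·pyridine, pyridine/THF, 0 °C to rt; product used at once
Reagents that add atoms: none
Why: Buffered HF·pyridine cleaves the secondary silyl ether without forming an alkoxide, which would attack the neighbouring ring B ester in a six-membered transition state.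

Step 26
Reactants: 37 2-[(1S,2S)-1-(benzyloxy)-2-({2-[(1R,2R)-1-(benzyloxy)-2-hydroxypropyl]-3,4,6-tris(benzyloxy)-5-methoxybenzoyl}oxy)propyl]-4,6-bis(benzyloxy)-5-methoxybenzoic acid
Product: 38 hepta-O-benzyl diolide (the target with all five phenolic and both benzylic hydroxyls as benzyl ethers)
Conditions: 2-chloro-1-methylpyridinium iodide, Et3N, CH2Cl2, reflux, slow addition at high dilution
Reagents that add atoms: none
Why: Mukaiyama macrolactonisation: the carboxylate is activated at oxygen by the pyridinium salt and the free carbinol closes the 12-membered ring at the ring A carbonyl, a 2-alkyl-4,6-dialkoxybenzoic acid of the type for which carboxyl-activated macrolactonisation is established. The two ortho-phenylene units and two planar ester groups leave few rotors, and the acyl–O bond formation touches no stereocentre.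

Step 27
Reactants: 38 hepta-O-benzyl diolide
Product: 39 CNP0086623.3
Conditions: H2 (1 atm), 10% Pd/C, EtOAc/MeOH, rt; filtration and evaporation without acid or base
Reagents that add atoms: none
Why: Hydrogenolysis of seven O-benzyl groups under neutral conditions; the O–CH2Ph bonds should cleave much faster than the hindered secondary aryl–CH–O bonds, and the reaction is stopped at full debenzylation so that the benzylic hydroxyls are kept and are not left to attack the neighbouring esters.

## Compound list

1 | 2-methoxyresorcinol | COc1c(O)cccc1O | starting material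
2 | 1,3-bis(tert-butyldimethylsilyloxy)-2-methoxybenzene | COc1c(O[Si](C)(C)C(C)(C)C)cccc1O[Si](C)(C)C(C)(C)C | intermediate
3 | 2-[3,5-bis(tert-butyldimethylsilyloxy)-4-methoxyphenyl]-4,4,5,5-tetramethyl-1,3,2-dioxaborolane | COc1c(O[Si](C)(C)C(C)(C)C)cc(cc1O[Si](C)(C)C(C)(C)C)B1OC(C)(C)C(C)(C)O1 | intermediate
4 | 2-[3,5-bis(benzyloxy)-4-methoxyphenyl]-4,4,5,5-tetramethyl-1,3,2-dioxaborolane | COc1c(OCc2ccccc2)cc(cc1OCc2ccccc2)B1OC(C)(C)C(C)(C)O1 | intermediate
5 | [3,5-bis(benzyloxy)-4-methoxyphenyl]boronic acid | COc1c(OCc2ccccc2)cc(cc1OCc2ccccc2)B(O)O | intermediate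
6 | (+)-pinanediol, (1S,2S,3R,5S) | O[C@@H]1C[C@@H]2C[C@H]([C@@]1(O)C)C2(C)C | starting material
7 | (+)-pinanediol [3,5-bis(benzyloxy)-4-methoxyphenyl]boronate | COc1c(OCc2ccccc2)cc(cc1OCc2ccccc2)B1O[C@@H]2C[C@@H]3C[C@H]([C@@]2(O1)C)C3(C)C | intermediate
8 | dichloromethane | ClCCl | starting material
9 | (+)-pinanediol {(S)-[3,5-bis(benzyloxy)-4-methoxyphenyl](chloro)methyl}boronate | COc1c(OCc2ccccc2)cc(cc1OCc2ccccc2)[C@@H](Cl)B1O[C@@H]2C[C@@H]3C[C@H]([C@@]2(O1)C)C3(C)C | intermediate
10 | (+)-pinanediol {(R)-(benzyloxy)[3,5-bis(benzyloxy)-4-methoxyphenyl]methyl}boronate | COc1c(OCc2ccccc2)cc(cc1OCc2ccccc2)[C@H](OCc2ccccc2)B1O[C@@H]2C[C@@H]3C[C@H]([C@@]2(O1)C)C3(C)C | intermediate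
11 | (+)-pinanediol {(1S,2S)-2-(benzyloxy)-2-[3,5-bis(benzyloxy)-4-methoxyphenyl]-1-chloroethyl}boronate | COc1c(OCc2ccccc2)cc(cc1OCc2ccccc2)[C@H](OCc2ccccc2)[C@@H](Cl)B1O[C@@H]2C[C@@H]3C[C@H]([C@@]2(O1)C)C3(C)C | intermediate (not isolated)
12 | (+)-pinanediol {(1R,2S)-1-(benzyloxy)-1-[3,5-bis(benzyloxy)-4-methoxyphenyl]propan-2-yl}boronate | COc1c(OCc2ccccc2)cc(cc1OCc2ccccc2)[C@H](OCc2ccccc2)[C@H](C)B1O[C@@H]2C[C@@H]3C[C@H]([C@@]2(O1)C)C3(C)C | intermediate
13 | (1S,2S)-1-(benzyloxy)-1-[3,5-bis(benzyloxy)-4-methoxyphenyl]propan-2-ol | COc1c(OCc2ccccc2)cc(cc1OCc2ccccc2)[C@H](OCc2ccccc2)[C@H](C)O | intermediate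
14 | (1S,2S)-1-(benzyloxy)-1-[3,5-bis(benzyloxy)-2-bromo-4-methoxyphenyl]propan-2-ol | COc1c(OCc2ccccc2)cc(c(Br)c1OCc2ccccc2)[C@H](OCc2ccccc2)[C@H](C)O | intermediate
15 | dilithio derivative of 14 (aryllithium at the former C–Br carbon, lithium alkoxide) | COc1c(OCc2ccccc2)cc(c([Li])c1OCc2ccccc2)[C@H](OCc2ccccc2)[C@H](C)O[Li] | intermediate (not isolated)
16 | 2-[(1S,2S)-1-(benzyloxy)-2-hydroxypropyl]-4,6-bis(benzyloxy)-5-methoxybenzoic acid | COc1c(OCc2ccccc2)cc(c(C(=O)O)c1OCc2ccccc2)[C@H](OCc2ccccc2)[C@H](C)O | intermediate (not isolated)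
17 | (3S,4S)-4,6,8-tris(benzyloxy)-7-methoxy-3-methylisochroman-1-one | COc1c(OCc3ccccc3)cc2c(c1OCc3ccccc3)C(=O)O[C@@H](C)[C@H]2OCc1ccccc1 | intermediate
18 | potassium 2-[(1S,2S)-1-(benzyloxy)-2-hydroxypropyl]-4,6-bis(benzyloxy)-5-methoxybenzoate | COc1c(OCc2ccccc2)cc(c(C(=O)[O-])c1OCc2ccccc2)[C@H](OCc2ccccc2)[C@H](C)O.[K+] | intermediate (not isolated)
19 | allyl 2-[(1S,2S)-1-(benzyloxy)-2-hydroxypropyl]-4,6-bis(benzyloxy)-5-methoxybenzoate | COc1c(OCc2ccccc2)cc(c(C(=O)OCC=C)c1OCc2ccccc2)[C@H](OCc2ccccc2)[C@H](C)O | intermediate
20 | (1S,2S)-1-(benzyloxy)-1-{2-[(allyloxy)carbonyl]-3,5-bis(benzyloxy)-4-methoxyphenyl}propan-2-yl 1H-imidazole-1-carboxylate | COc1c(OCc2ccccc2)cc(c(C(=O)OCC=C)c1OCc2ccccc2)[C@H](OCc2ccccc2)[C@H](C)OC(=O)n1ccnc1 | intermediate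
21 | (−)-pinanediol, (1R,2R,3S,5R) | O[C@H]1C[C@H]2C[C@@H]([C@]1(O)C)C2(C)C | starting material
22 | (−)-pinanediol [3,5-bis(benzyloxy)-4-methoxyphenyl]boronate | COc1c(OCc2ccccc2)cc(cc1OCc2ccccc2)B1O[C@H]2C[C@H]3C[C@@H]([C@]2(O1)C)C3(C)C | intermediate
23 | (−)-pinanediol {(R)-[3,5-bis(benzyloxy)-4-methoxyphenyl](chloro)methyl}boronate | COc1c(OCc2ccccc2)cc(cc1OCc2ccccc2)[C@H](Cl)B1O[C@H]2C[C@H]3C[C@@H]([C@]2(O1)C)C3(C)C | intermediate
24 | (−)-pinanediol {(S)-(benzyloxy)[3,5-bis(benzyloxy)-4-methoxyphenyl]methyl}boronate | COc1c(OCc2ccccc2)cc(cc1OCc2ccccc2)[C@@H](OCc2ccccc2)B1O[C@H]2C[C@H]3C[C@@H]([C@]2(O1)C)C3(C)C | intermediate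
25 | (−)-pinanediol {(1R,2R)-2-(benzyloxy)-2-[3,5-bis(benzyloxy)-4-methoxyphenyl]-1-chloroethyl}boronate | COc1c(OCc2ccccc2)cc(cc1OCc2ccccc2)[C@@H](OCc2ccccc2)[C@H](Cl)B1O[C@H]2C[C@H]3C[C@@H]([C@]2(O1)C)C3(C)C | intermediate (not isolated)
26 | (−)-pinanediol {(1S,2R)-1-(benzyloxy)-1-[3,5-bis(benzyloxy)-4-methoxyphenyl]propan-2-yl}boronate | COc1c(OCc2ccccc2)cc(cc1OCc2ccccc2)[C@@H](OCc2ccccc2)[C@@H](C)B1O[C@H]2C[C@H]3C[C@@H]([C@]2(O1)C)C3(C)C | intermediate
27 | (1R,2R)-1-(benzyloxy)-1-[3,5-bis(benzyloxy)-4-methoxyphenyl]propan-2-ol | COc1c(OCc2ccccc2)cc(cc1OCc2ccccc2)[C@@H](OCc2ccccc2)[C@@H](C)O | intermediate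
28 | tert-butyl{[(1R,2R)-1-(benzyloxy)-1-[3,5-bis(benzyloxy)-4-methoxyphenyl]propan-2-yl]oxy}dimethylsilane | COc1c(OCc2ccccc2)cc(cc1OCc2ccccc2)[C@@H](OCc2ccccc2)[C@@H](C)O[Si](C)(C)C(C)(C)C | intermediate
29 | tert-butyl{[(1R,2R)-1-(benzyloxy)-1-[3,5-bis(benzyloxy)-2,6-dibromo-4-methoxyphenyl]propan-2-yl]oxy}dimethylsilane | COc1c(OCc2ccccc2)c(Br)c(c(Br)c1OCc2ccccc2)[C@@H](OCc2ccccc2)[C@@H](C)O[Si](C)(C)C(C)(C)C | intermediate
30 | aryllithium from 29 (one bromine replaced by lithium) | COc1c(OCc2ccccc2)c(Br)c(c([Li])c1OCc2ccccc2)[C@@H](OCc2ccccc2)[C@@H](C)O[Si](C)(C)C(C)(C)C | intermediate (not isolated)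
31 | dimethyl {2-[(1R,2R)-1-(benzyloxy)-2-(tert-butyldimethylsilyloxy)propyl]-4,6-bis(benzyloxy)-3-bromo-5-methoxyphenyl}boronate | COc1c(OCc2ccccc2)c(Br)c(c(B(OC)OC)c1OCc2ccccc2)[C@@H](OCc2ccccc2)[C@@H](C)O[Si](C)(C)C(C)(C)C | intermediate (not isolated)
32 | 2-[(1R,2R)-1-(benzyloxy)-2-(tert-butyldimethylsilyloxy)propyl]-4,6-bis(benzyloxy)-3-bromo-5-methoxyphenol | COc1c(OCc2ccccc2)c(Br)c(c(O)c1OCc2ccccc2)[C@@H](OCc2ccccc2)[C@@H](C)O[Si](C)(C)C(C)(C)C | intermediate
33 | tert-butyl{[(1R,2R)-1-(benzyloxy)-1-[2,3,5-tris(benzyloxy)-6-bromo-4-methoxyphenyl]propan-2-yl]oxy}dimethylsilane | COc1c(OCc2ccccc2)c(Br)c(c(OCc2ccccc2)c1OCc2ccccc2)[C@@H](OCc2ccccc2)[C@@H](C)O[Si](C)(C)C(C)(C)C | intermediate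
34 | aryllithium from 33 (bromine replaced by lithium) | COc1c(OCc2ccccc2)c([Li])c(c(OCc2ccccc2)c1OCc2ccccc2)[C@@H](OCc2ccccc2)[C@@H](C)O[Si](C)(C)C(C)(C)C | intermediate (not isolated)
35 | allyl 2-[(1S,2S)-1-(benzyloxy)-2-({2-[(1R,2R)-1-(benzyloxy)-2-(tert-butyldimethylsilyloxy)propyl]-3,4,6-tris(benzyloxy)-5-methoxybenzoyl}oxy)propyl]-4,6-bis(benzyloxy)-5-methoxybenzoate | COc1c(OCc2ccccc2)cc(c(C(=O)OCC=C)c1OCc2ccccc2)[C@H](OCc2ccccc2)[C@H](C)OC(=O)c1c(OCc2ccccc2)c(OC)c(OCc2ccccc2)c(OCc2ccccc2)c1[C@@H](OCc2ccccc2)[C@@H](C)O[Si](C)(C)C(C)(C)C | intermediate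
36 | 2-[(1S,2S)-1-(benzyloxy)-2-({2-[(1R,2R)-1-(benzyloxy)-2-(tert-butyldimethylsilyloxy)propyl]-3,4,6-tris(benzyloxy)-5-methoxybenzoyl}oxy)propyl]-4,6-bis(benzyloxy)-5-methoxybenzoic acid | COc1c(OCc2ccccc2)cc(c(C(=O)O)c1OCc2ccccc2)[C@H](OCc2ccccc2)[C@H](C)OC(=O)c1c(OCc2ccccc2)c(OC)c(OCc2ccccc2)c(OCc2ccccc2)c1[C@@H](OCc2ccccc2)[C@@H](C)O[Si](C)(C)C(C)(C)C | intermediate
37 | 2-[(1S,2S)-1-(benzyloxy)-2-({2-[(1R,2R)-1-(benzyloxy)-2-hydroxypropyl]-3,4,6-tris(benzyloxy)-5-methoxybenzoyl}oxy)propyl]-4,6-bis(benzyloxy)-5-methoxybenzoic acid (seco acid) | COc1c(OCc2ccccc2)cc(c(C(=O)O)c1OCc2ccccc2)[C@H](OCc2ccccc2)[C@H](C)OC(=O)c1c(OCc2ccccc2)c(OC)c(OCc2ccccc2)c(OCc2ccccc2)c1[C@@H](OCc2ccccc2)[C@@H](C)O | intermediate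
38 | hepta-O-benzyl diolide (target with five phenolic and two benzylic hydroxyls as benzyl ethers; ring A chain S,S, ring B chain R,R) | COc1c(OCc3ccccc3)cc2c(c1OCc3ccccc3)C(=O)O[C@H](C)[C@H](OCc3ccccc3)c1c(OCc3ccccc3)c(OCc3ccccc3)c(OC)c(OCc3ccccc3)c1C(=O)O[C@@H](C)[C@H]2OCc1ccccc1 | intermediate
39 | CNP0086623.3 | COc1c(O)cc2c(c1O)C(=O)O[C@H](C)[C@H](O)c1c(O)c(O)c(OC)c(O)c1C(=O)O[C@@H](C)[C@H]2O | target

## Step count and risks

Total step count: 27. Longest linear sequence: 18 steps (steps 1–4, 14–22 and 23–27 through ring B; the ring A branch through steps 1–13 and 23–27 is equally long).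

Step 8 (key step). The most likely failures are β-elimination of benzyloxide from the ate complexes, chloride exchange at the CHCl carbon of 11 before the Grignard reagent arrives (epimerisation), and slow migration of the α-oxygenated carbon, which lets LiCHCl2 decompose first. The fallback sets out from 10 and returns at 12 and delivers the CH(CH3) unit in one piece. Ethyl 2,4,6-triisopropylbenzoate is deprotonated with s-BuLi and (+)-sparteine in Et2O at −78 °C to (R)-1-lithioethyl 2,4,6-triisopropylbenzoate F1. Boronate 10 is added, the ate complex forms with retention, and on warming (with MgBr2·OEt2 if needed) the benzylic carbon migrates with inversion at the carbenoid carbon and loss of the benzoate to give 12. The same two atoms are joined, but no chloride-bearing borate and no Grignard reagent are involved.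

Step 26. Three processes may compete with ring closure: participation of the neighbouring benzylic benzyloxy oxygen at the activated carboxyl with loss of its benzyl group (five-ring closure), translactonisation of the free carbinol onto the ring B ester, and oligomerisation. The fallback closes the same ester by alkylation instead of acylation; it sets out from 35 and returns at 38. HF·pyridine removes the silyl group to give hydroxy diester F2. A Mitsunobu reaction with chloroacetic acid (PPh3, DIAD) then inverts the carbinol to chloroacetate F3, and thiourea/NaHCO3 in EtOH removes the chloroacetyl group to give the (1R,2S)-alcohol F4. Pd(PPh3)4/morpholine cleaves the allyl ester to the epimeric seco acid F5, and PPh3/DIAD at high dilution lets the ring A carboxylate displace the activated carbinol with a second inversion, which gives 38.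

Step 23. Proton transfer to aryllithium 34 from the allylic or benzylic C–H bonds of 20, or attack at the allyl ester, would return debrominated arene and consume the electrophile. The fallback sets out from 34 and returns at 35: 34 is quenched with CO2 to give benzoic acid F6, and F6 is joined to alcohol 19 by carboxyl activation with 2-chloro-1-methylpyridinium iodide and Et3N. This route is conventional but asks a hexasubstituted acid to acylate, which is why it is the second choice.

Step 21. Exchange of both bromines, or proton quench of aryllithium 30 before borylation, would give mixtures that are hard to separate. The fallback sets out from 28 and returns at 33 by introducing the two substituents one at a time. One equivalent of NBS gives monobromide F7, and n-BuLi, B(OMe)3 and basic H2O2 convert it into phenol F8. BnBr/K2CO3 then gives tris(benzyloxy) arene F9, and NBS brominates the single remaining ring position to give 33.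

## Further compounds

F1 | step 8 | (R)-1-lithioethyl 2,4,6-triisopropylbenzoate | C[C@@H]([Li])OC(=O)c1c(C(C)C)cc(C(C)C)cc1C(C)C
F2 | step 26 | allyl 2-[(1S,2S)-1-(benzyloxy)-2-({2-[(1R,2R)-1-(benzyloxy)-2-hydroxypropyl]-3,4,6-tris(benzyloxy)-5-methoxybenzoyl}oxy)propyl]-4,6-bis(benzyloxy)-5-methoxybenzoate | COc1c(OCc2ccccc2)cc(c(C(=O)OCC=C)c1OCc2ccccc2)[C@H](OCc2ccccc2)[C@H](C)OC(=O)c1c(OCc2ccccc2)c(OC)c(OCc2ccccc2)c(OCc2ccccc2)c1[C@@H](OCc2ccccc2)[C@@H](C)O
F3 | step 26 | chloroacetate of the inverted carbinol, ring B chain (1R,2S) | COc1c(OCc2ccccc2)cc(c(C(=O)OCC=C)c1OCc2ccccc2)[C@H](OCc2ccccc2)[C@H](C)OC(=O)c1c(OCc2ccccc2)c(OC)c(OCc2ccccc2)c(OCc2ccccc2)c1[C@@H](OCc2ccccc2)[C@H](C)OC(=O)CCl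
F4 | step 26 | epimeric hydroxy diester, ring B chain (1R,2S) | COc1c(OCc2ccccc2)cc(c(C(=O)OCC=C)c1OCc2ccccc2)[C@H](OCc2ccccc2)[C@H](C)OC(=O)c1c(OCc2ccccc2)c(OC)c(OCc2ccccc2)c(OCc2ccccc2)c1[C@@H](OCc2ccccc2)[C@H](C)O
F5 | step 26 | epimeric seco acid, ring B chain (1R,2S) | COc1c(OCc2ccccc2)cc(c(C(=O)O)c1OCc2ccccc2)[C@H](OCc2ccccc2)[C@H](C)OC(=O)c1c(OCc2ccccc2)c(OC)c(OCc2ccccc2)c(OCc2ccccc2)c1[C@@H](OCc2ccccc2)[C@H](C)O
F6 | step 23 | 2-[(1R,2R)-1-(benzyloxy)-2-(tert-butyldimethylsilyloxy)propyl]-3,4,6-tris(benzyloxy)-5-methoxybenzoic acid | COc1c(OCc2ccccc2)c(C(=O)O)c(c(OCc2ccccc2)c1OCc2ccccc2)[C@@H](OCc2ccccc2)[C@@H](C)O[Si](C)(C)C(C)(C)C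
F7 | step 21 | tert-butyl{[(1R,2R)-1-(benzyloxy)-1-[3,5-bis(benzyloxy)-2-bromo-4-methoxyphenyl]propan-2-yl]oxy}dimethylsilane | COc1c(OCc2ccccc2)cc(c(Br)c1OCc2ccccc2)[C@@H](OCc2ccccc2)[C@@H](C)O[Si](C)(C)C(C)(C)C
F8 | step 21 | 2-[(1R,2R)-1-(benzyloxy)-2-(tert-butyldimethylsilyloxy)propyl]-4,6-bis(benzyloxy)-5-methoxyphenol | COc1c(OCc2ccccc2)cc(c(O)c1OCc2ccccc2)[C@@H](OCc2ccccc2)[C@@H](C)O[Si](C)(C)C(C)(C)C
F9 | step 21 | tert-butyl{[(1R,2R)-1-(benzyloxy)-1-[2,3,5-tris(benzyloxy)-4-methoxyphenyl]propan-2-yl]oxy}dimethylsilane | COc1c(OCc2ccccc2)cc(c(OCc2ccccc2)c1OCc2ccccc2)[C@@H](OCc2ccccc2)[C@@H](C)O[Si](C)(C)C(C)(C)C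
A1 | alternative 1 | (E)-configured 4-alkenyl-2-tert-butoxy-4-hydroxy-3-methoxycyclobut-2-en-1-one bearing the PMB-oxymethyl arm and the (R,R)-diol acetonide (carbinol carbon of the four-membered ring either configuration) | O=C1C(OC(C)(C)C)=C(OC)C1(O)/C(COCc2ccc(OC)cc2)=C/[C@H]2OC(C)(C)O[C@@H]2C
A2 | alternative 1 | ring B hydroquinone with (R,R)-diol acetonide | Oc1c(OC(C)(C)C)c(OC)c(O)c(COCc2ccc(OC)cc2)c1[C@H]1OC(C)(C)O[C@@H]1C
A3 | alternative 2 | seco acid with free ring A carboxyl and (S)-configured ring B C-methyl carbinol, benzylic oxygens as TBS ethers | COc1c(OCc3ccccc3)cc(c(C(=O)O)c1OCc3ccccc3)[C@H](O[Si](C)(C)C(C)(C)C)[C@H](C)OC(=O)c1c(OCc3ccccc3)c(OC)c(OCc3ccccc3)c(OCc3ccccc3)c1[C@@H](O[Si](C)(C)C(C)(C)C)[C@H](C)O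
A4 | alternative 2 | protected diolide (phenols as benzyl ethers, benzylic oxygens as TBS ethers) | COc1c(OCc3ccccc3)cc2c(c1OCc3ccccc3)C(=O)O[C@H](C)[C@H](O[Si](C)(C)C(C)(C)C)c1c(OCc3ccccc3)c(OCc3ccccc3)c(OC)c(OCc3ccccc3)c1C(=O)O[C@@H](C)[C@H]2O[Si](C)(C)C(C)(C)C
A5 | alternative 3 | 12-membered ynoate diolide (alkyne in place of the two ring A carbons) | C2#CC(=O)O[C@H](C)[C@H](O[Si](C)(C)C(C)(C)C)c1c(OCc3ccccc3)c(OCc3ccccc3)c(OC)c(OCc3ccccc3)c1C(=O)O[C@@H](C)[C@H]2O[Si](C)(C)C(C)(C)C
A6 | alternative 3 | 1,2-dimethoxy-1,3-bis(trimethylsilyloxy)buta-1,3-diene (mixture of ketene acetal isomers) | COC(O[Si](C)(C)C)=C(OC)C(O[Si](C)(C)C)=C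
A7 | alternative 3 | diolide with ring A phenols free | COc1c(O)cc2c(c1O)C(=O)O[C@H](C)[C@H](O[Si](C)(C)C(C)(C)C)c1c(OCc3ccccc3)c(OCc3ccccc3)c(OC)c(OCc3ccccc3)c1C(=O)O[C@@H](C)[C@H]2O[Si](C)(C)C(C)(C)C
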